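Late in the east run, which is the flask asked about, target stays flat while starting material falls from 11% to 1%, and I reckon from that flatness.

| flask | starting material | other conformer | protic impurity | temperature | remark | time |
|---|---|---|---|---|---|---|
| east | 0.020 M | 0.50 equiv | 4 mM | 25 °C | the very flask that is asked about, followed so far |  |
| west | 0.010 M | 0.50 equiv | 4 mM | 10 °C | run made earlier |  |
| flask | 0.020 M | 0.500 equiv | 4.00 mM | 25 °C |  | 3.0 d |

| run | time / d | target / % | starting material / % |
|---|---|---|---|
| east | 0.625 | 27 | 11 |
| east | 1.25 | 26 | 4 |
| east | 1.67 | 27 | 1 |
| east | 2.50 | 24 | 4 |
| west | 0.208 | 5 | 59 |
| west | 0.417 | 6 | 60 |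
| west | 1.04 | 10 | 50 |
| west | 2.50 | 18 | 31 |

(scatter of a reading: 1.5 percentage points)

- Thursday's: at 3.0 d add starting material, 50.0% of the amount charged, then wait 20 h
- Wednesday's: at 3.0 d take out 90% of the target then present, then wait 20 h
- Friday's: change nothing and wait 20 h more
- Saturday's: at 3.0 d raise the temperature by 10 K, then wait 20 h

1. target, in percent of the starting material and other conformer together first charged, at 3.0 d
2. what to do for the largest gain in target; "none" if nothing gains more than 2 percentage points (Thursday's / Wednesday's / Friday's / Saturday's / none)
3. target present, with what was taken out counted in, in percent of the starting material and other conformer together first charged, after Thursday's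
4. target present, with what was taken out counted in, in percent of the starting material and other conformer together first charged, after Friday's

- removed target is counted in
- additions bring no volume worth counting

At 2.50 d in the east flask, the readings of target and starting material together make 28.0%, so by those readings 72.0% of the charge stands in forms that are not read, the other conformer among them. My assumption is that these forms exchange with target by first-order steps, so that I treat the east flask as under thermodynamic control. On that assumption the part standing as target carries no concentration of starting material. The mean of the east target readings gives 26.0% as the plateau share, the part of the charge that stands as target on the flat stretch; it is a reading and carries their scatter.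

I take the settings in turn. On my assumption Friday's waiting leaves the share alone, so I expect target to stay at 26.0%. Thursday's addition brings 33.3% of the first charge, which divides by the same share, so I reckon 34.7%. Wednesday's removal takes out 23.4%, and I take 20 h as enough for the pool left behind to divide again, so with the removed target counted in I reckon 43.3%, which is more than I reckon for Thursday's. Saturday's heat may move the share itself, but target in the west run at 10 °C is still rising at its last reading of 18%, so that run gives me no plateau to compare and I leave Saturday's unsized.

The forecast gives 25.5% now, 25.5% after Friday's and 33% after Thursday's, and it chooses Thursday's, holding that “nothing shows target is equilibrium-limited”. My reckoning differs from it there, since I put Wednesday's above Thursday's.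

The flask gives 28.4%, then 29.4% after Friday's and 39.7% after Thursday's, and Saturday's is best, gaining 24 percentage points.

    other conformer ⇌ dormant form (K = 5.20, k = 0.00495 min⁻¹, Ea = 93.0 kJ mol⁻¹, ΔH = −78.0 kJ mol⁻¹)
    other conformer + protic impurity → quenched substrate (k = 0.137 L mol⁻¹ min⁻¹, Ea = 48.0 kJ mol⁻¹)
    other conformer → isomer of the product (k = 0.00238 min⁻¹, Ea = 105 kJ mol⁻¹)
    starting material → target (k = 0.00133 min⁻¹, Ea = 105 kJ mol⁻¹)
    target ⇌ isomer of the product (K = 1.96, k = 0.00153 min⁻¹, Ea = 87.0 kJ mol⁻¹, ΔH = −69.0 kJ mol⁻¹)
    starting material ⇌ other conformer (K = 0.877, k = 8.44 × 10⁻⁴ min⁻¹, Ea = 105 kJ mol⁻¹, ΔH = −3.00 kJ mol⁻¹)
    (constants at 25 °C)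

Target and isomer of the product relax into each other with a half-life of 0.208 d by that step alone, both ways together, short against the 3.0 d of the flask. With the plateau share of 26.0% as read, my reckoned gain for Wednesday's comes to 17 points, and the flask gives 17 points. The same share of 26.0% stands against 28.6% in the neighbour flask with 0.034 M of starting material.

Readings and results come from a simulation for an exercise; noise was put on by code.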